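**Retrosynthetic overview**
1. Target ⇒ late oxirane closure and CH2OH → CHO; the 4-methylpent-3-enyl chain comes from a C1 vinyl group (hydroboration/Suzuki–Miyaura); the 12-membered ring comes from an intramolecular B-alkyl Suzuki–Miyaura coupling at the homoallylic arm, the allylic arm from a Negishi coupling.
2. Key disconnection: the cyclohexane is cut at C2–C3 and C5–C6 ([3+3]) into an achiral malonate-derived 1,5-dialdehyde and an α-silyloxy vinyl ketone, joined in one pot by amine-catalysed Michael addition and enolexo aldol closure, then lactonisation.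
3. Enabling feature: quaternary ring carbon C1 lies between methines C2 and C6, whose exocyclic CH2 groups (the first atoms of the 12-membered ring) are formyl carbons at the aldehyde level, so C2 and C6 are the two α-carbons of one dialdehyde, while C3–C4–C5(–CH2O) is a vinyl ketone.
4. The two carbon substituents on C1 start as identical esters; the C5 oxygen, cis-1,3 to one of them, tells them apart through a bridging γ-lactone.
5. Ring order: cyclohexane (with temporary γ-lactone) → 12-membered carbocycle → oxirane.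

Key step: step 5

**Remarks**
- The target is taken as drawn: both ring alkenes are Z, and the two bonds from the cyclohexane into the 12-membered ring are trans to each other.
- Core numbering used in all names: C1 = quaternary carbon (formyl and 4-methylpent-3-enyl in the target), C2 = methine with the allylic arm, C3 and C4 = ring CH2, C5 = oxygenated quaternary carbon, C6 = methine with the homoallylic arm. β is the face of the C2 arm, α the other face; in every ring compound the C2 arm is β, the C6 arm α, the C5 CH2O β, the C5 oxygen α, the C1 ester/formyl carbon β and the C1 lactone/vinyl/alkenyl carbon α.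
- Compounds marked "not isolated" are carried on crude.

**Step 1**
Reactants: 1 dimethyl 2,2-diallylmalonate
Product: 2 dimethyl 2,2-bis(2-oxoethyl)propanedioate
Conditions: O3, CH2Cl2, −78 °C; then Me2S, −78 °C → rt
Reagents that add atoms: ozone [O-][O+]=O
Why: Ozonolysis with reductive work-up cleaves both terminal alkenes to the dialdehyde; no stereocentre is involved.

**Step 2**
Reactants: 3 but-3-ene-1,2-diol (racemic)
Product: 4 1-[(tert-butyldiphenylsilyl)oxy]but-3-en-2-ol
Conditions: t-BuPh2SiCl (1.0 equiv), imidazole, CH2Cl2, 0 °C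
Reagents that add atoms: tert-butyl(chloro)diphenylsilane CC(C)(C)[Si](Cl)(c1ccccc1)c1ccccc1
Why: Silyl ether formation should be selective for the primary hydroxyl of the 1,2-diol on steric grounds.

**Step 3**
Reactants: 4 1-[(tert-butyldiphenylsilyl)oxy]but-3-en-2-ol
Product: 5 1-[(tert-butyldiphenylsilyl)oxy]but-3-en-2-one
Conditions: Dess–Martin periodinane, CH2Cl2, 0 °C → rt; used at once
Reagents that add atoms: none
Why: Dess–Martin oxidation of the secondary allylic alcohol should give the vinyl ketone without touching the silyl ether; the stereocentre of 4 is removed.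

**Step 4**
Reactants: 6 2-(2-bromoethyl)-1,3-dioxolane
Product: 10 2-[(3Z)-4-iodo-3-methylbut-3-en-1-yl]-1,3-dioxolane, via Grignard reagent 7 (not isolated), via alkylcopper 8 (not isolated), via alkenylcopper 9 (not isolated)
Conditions: Mg, THF; CuBr·SMe2 (1 equiv), Et2O/Me2S, −45 °C; propyne, −25 °C; I2, −78 → 0 °C
Reagents that add atoms: propyne CC#C; iodine II
Why: Normant carbocupration adds the alkylcopper syn across propyne with copper on the terminal carbon, and iodinolysis with retention should give the (Z)-alkenyl iodide in which iodine and the acetal chain are cis.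

**Step 5**
Reactants: 2 dimethyl 2,2-bis(2-oxoethyl)propanedioate; 5 1-[(tert-butyldiphenylsilyl)oxy]but-3-en-2-one
Product: 13 bridged γ-lactone dialdehyde methyl ester, via Michael adduct 11 (not isolated), via aldol 12 (not isolated)
Conditions: (S)-α,α-diphenylprolinol trimethylsilyl ether (15 mol%), 4-nitrophenol (15 mol%), toluene, 0 °C → rt, 5 added slowly to 2 (1.2 equiv); then p-TsOH (25 mol%), 40 °C
Reagents that add atoms: none
Why: The amine condenses with one of the two homotopic formyl arms of 2 and the (E)-enamine adds through its unshielded Si face to the β-carbon of 5 (enamine Michael addition, bond C2–C3); the amine then forms the enamine of the second, still unbranched arm, which attacks the α-silyloxy ketone (intramolecular aldol, bond C5–C6), and acid finally closes the γ-lactone. The closest known reaction types are the amine-catalysed Michael addition of aldehydes to vinyl ketones and the amine-catalysed enolexo aldolisation of keto aldehydes, here run as one domino sequence. The cyclohexane closes by a 6-(enolexo)-exo-trig aldol addition through a chair, and the lactone by 5-exo-trig attack of the axial C5 hydroxyl on the syn-axial ester. C2 and C6 are both set by the catalyst (the same Si-face rule at two enamines makes them homochiral, hence trans across C1); C5 is set by the chair in which the bulky CH2OSi group is equatorial and the carbonyl oxygen axial, which avoids a 1,3-diaxial clash with the axial ester; C1 is set by the lactonisation, because only the ester cis to the C5 oxygen can close, which ties C1 to C5. The step needs mono- over bis-Michael addition (slow addition of 5 to excess 2, fast intramolecular aldol), aldehyde- over ketone-enamine formation (the hindered amine activates only aldehydes), and no dehydration or epimerisation (both formyl groups of the product are α-branched and should no longer form enamines, and lactonisation is run under acid).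

**Step 6**
Reactants: 13 bridged γ-lactone dialdehyde methyl ester
Product: 15 2β-iodomethyl 6α-formyl lactone ester, via primary alcohol 14 (not isolated)
Conditions: NaBH4 (0.5 equiv), MeOH/CH2Cl2, −78 °C; aqueous NH4Cl work-up; then PPh3, I2, imidazole, CH2Cl2, 0 °C
Reagents that add atoms: iodine II
Why: Chemoselective borohydride reduction then Appel iodination: the C2 formyl group has one quaternary neighbour whereas the C6 formyl group lies between two fully substituted carbons next to the silyloxymethyl group, so hydride should reach C2-CHO first, and immediate iodination should keep the cis hydroxy ester from closing to a fused lactone.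

**Step 7**
Reactants: 15 2β-iodomethyl 6α-formyl lactone ester
Product: 16 2β-iodomethyl 6α-vinyl lactone ester
Conditions: Tebbe reagent Cp2Ti(μ-Cl)(μ-CH2)AlMe2 (1.1 equiv), pyridine (cat.), THF/toluene, −40 → 0 °C
Reagents that add atoms: Tebbe reagent C=[Ti](C1C=CC=C1)C1C=CC=C1.C[Al](C)Cl
Why: Tebbe methylenation should convert the hindered, base-sensitive β-acyloxy aldehyde to the vinyl group under non-basic conditions at which ester, lactone and alkyl iodide do not react.

**Step 8**
Reactants: 16 2β-iodomethyl 6α-vinyl lactone ester; 10 2-[(3Z)-4-iodo-3-methylbut-3-en-1-yl]-1,3-dioxolane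
Product: 18 2β-[(2Z)-5-(1,3-dioxolan-2-yl)-3-methylpent-2-en-1-yl] 6α-vinyl lactone ester, via alkylzinc iodide 17 (not isolated)
Conditions: Zn dust (activated with 1,2-dibromoethane and Me3SiCl), DMA/THF, 40 °C; then 10, Pd(PPh3)4 (5 mol%), rt → 40 °C
Reagents that add atoms: none
Why: Negishi coupling: zinc inserts into the primary C–I bond and the alkylzinc iodide should couple with the alkenyl iodide with retention of the (Z)-geometry, organozinc reagents tolerating ester, lactone and silyl ether.

**Step 9**
Reactants: 18 dioxolane-bearing 6α-vinyl lactone ester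
Product: 19 2β-[(2Z)-3-methyl-6-oxohex-2-en-1-yl] 6α-vinyl lactone ester
Conditions: 1 M HCl, THF, rt
Reagents that add atoms: water O
Why: Acid-catalysed acetal hydrolysis should free the aldehyde while the tert-butyldiphenylsilyl ether, the lactone and the (Z)-alkene are stable to dilute acid.

**Step 10**
Reactants: 19 aldehyde-bearing 6α-vinyl lactone ester
Product: 20 2β-[(2Z,6Z)-7-iodo-3-methylocta-2,6-dien-1-yl] 6α-vinyl lactone ester
Conditions: EtPPh3I, n-BuLi, THF, rt; I2, −78 °C; NaN(SiMe3)2, −20 °C; then 19, −78 °C → rt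
Reagents that add atoms: ethyltriphenylphosphonium iodide CC[P+](c1ccccc1)(c1ccccc1)c1ccccc1.[I-]; iodine II
Why: Stork–Zhao-type Wittig olefination with the α-iodo ylide should give the (Z)-2-iodoalk-2-ene (iodine cis to the chain) under kinetic control at low temperature.

**Step 11**
Reactants: 20 alkenyl iodide-bearing 6α-vinyl lactone ester
Product: 22 macrocyclic lactone ester, via alkylborane 21 (not isolated)
Conditions: 9-BBN, THF, rt → 50 °C; then slow addition to PdCl2(dppf) (15 mol%; dppf = 1,1'-bis(diphenylphosphino)ferrocene), AsPh3, Cs2CO3, DMF/THF/H2O, 50 °C, high dilution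
Reagents that add atoms: none
Why: B-alkyl Suzuki–Miyaura macrocyclisation: 9-BBN should add only to the monosubstituted alkene, and intramolecular coupling with the alkenyl iodide should close the 12-membered ring with retention of the (Z)-geometry; no stereocentre is formed.

**Step 12**
Reactants: 22 macrocyclic lactone ester
Product: 23 macrocyclic lactol ester (anomeric mixture)
Conditions: i-Bu2AlH (1.1 equiv), CH2Cl2, −78 °C
Reagents that add atoms: none
Why: Partial reduction of a lactone to the lactol: the strained bridged γ-lactone should be attacked before the methyl ester on the same quaternary carbon, and the new lactol centre is of no consequence because it is destroyed in step 13.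

**Step 13**
Reactants: 23 macrocyclic lactol ester
Product: 24 1α-vinyl 5α-hydroxy macrocyclic ester
Conditions: Ph3PCH3Br, KN(SiMe3)2 (excess), THF, 0 → 50 °C
Reagents that add atoms: methyltriphenylphosphonium bromide C[P+](c1ccccc1)(c1ccccc1)c1ccccc1.[Br-]
Why: Wittig methylenation of the ring-opened lactol (hydroxy aldehyde) should give the vinyl group and free the tertiary C5 hydroxyl, the hindered methyl ester being inert to the ylide.

**Step 14**
Reactants: 24 1α-vinyl 5α-hydroxy macrocyclic ester
Product: 26 1α-(4-methylpent-3-enyl) 5α-hydroxy macrocyclic ester, via alkylborane 25 (not isolated)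
Conditions: 9-BBN (excess), THF, 50 °C; then 1-bromo-2-methylprop-1-ene, PdCl2(dppf) (5 mol%), aqueous K3PO4, DMF, 50 °C
Reagents that add atoms: 1-bromo-2-methylprop-1-ene CC(C)=CBr
Why: Hydroboration of the only monosubstituted alkene and B-alkyl Suzuki–Miyaura coupling with the alkenyl bromide should build the side chain, the trisubstituted ring alkenes being too hindered for 9-BBN.

**Step 15**
Reactants: 26 1α-(4-methylpent-3-enyl) 5α-hydroxy macrocyclic ester
Product: 27 1β-hydroxymethyl silyl ether
Conditions: LiAlH4, THF, 0 → 40 °C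
Reagents that add atoms: none
Why: Hydride reduction of the neopentyl methyl ester to the primary alcohol; silyl ether and alkenes are inert.

**Step 16**
Reactants: 27 1β-hydroxymethyl silyl ether
Product: 28 triol
Conditions: n-Bu4NF, THF, rt → 40 °C
Reagents that add atoms: none
Why: Fluoride-mediated desilylation should liberate the primary hydroxyl of the 1,2-diol.

**Step 17**
Reactants: 28 triol
Product: 29 5β-tosyloxymethyl diol
Conditions: TsCl (1.05 equiv), Bu2SnO (5 mol%), Et3N, CH2Cl2, 0 °C → rt
Reagents that add atoms: 4-methylbenzenesulfonyl chloride Cc1ccc(cc1)S(Cl)(=O)=O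
Why: Tin-catalysed regioselective sulfonylation: the stannylene acetal forms only at the 1,2-diol, so the primary hydroxyl next to the tertiary carbinol should be tosylated in preference to the isolated neopentyl hydroxyl.

**Step 18**
Reactants: 29 5β-tosyloxymethyl diol
Product: 30 1β-formyl 5β-tosyloxymethyl 5α-alcohol
Conditions: (n-Pr4N)RuO4 (5 mol%), N-methylmorpholine N-oxide, 4 Å molecular sieves, CH2Cl2, rt
Reagents that add atoms: none
Why: Ley–Griffith oxidation of the remaining primary alcohol should give the non-enolisable aldehyde while the tertiary alcohol and the sulfonate are untouched.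

**Step 19**
Reactants: 30 1β-formyl 5β-tosyloxymethyl 5α-alcohol
Product: 31 target spiro-epoxy aldehyde
Conditions: K2CO3, MeOH, 0 °C → rt
Reagents that add atoms: none
Why: Intramolecular Williamson-type displacement (3-exo-tet) of the tosylate by the tertiary alkoxide should close the spiro-oxirane with retention at C5, because the C5–O bond is not broken.

**Compound list**
1 | dimethyl 2,2-di(prop-2-en-1-yl)propanedioate (dimethyl diallylmalonate) | C=CCC(CC=C)(C(=O)OC)C(=O)OC | starting material
2 | dimethyl 2,2-bis(2-oxoethyl)propanedioate | O=CCC(CC=O)(C(=O)OC)C(=O)OC | intermediate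
3 | but-3-ene-1,2-diol (racemic) | C=CC(O)CO | starting material
4 | 1-[(tert-butyldiphenylsilyl)oxy]but-3-en-2-ol (racemic) | C=CC(O)CO[Si](c1ccccc1)(c1ccccc1)C(C)(C)C | intermediate
5 | 1-[(tert-butyldiphenylsilyl)oxy]but-3-en-2-one | C=CC(=O)CO[Si](c1ccccc1)(c1ccccc1)C(C)(C)C | intermediate
6 | 2-(2-bromoethyl)-1,3-dioxolane | BrCCC1OCCO1 | starting material
7 | [2-(1,3-dioxolan-2-yl)ethyl]magnesium bromide | Br[Mg]CCC1OCCO1 | intermediate (not isolated)
8 | [2-(1,3-dioxolan-2-yl)ethyl]copper | [Cu]CCC1OCCO1 | intermediate (not isolated)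
9 | [(1Z)-4-(1,3-dioxolan-2-yl)-2-methylbut-1-en-1-yl]copper | [Cu]/C=C(/C)CCC1OCCO1 | intermediate (not isolated)
10 | 2-[(3Z)-4-iodo-3-methylbut-3-en-1-yl]-1,3-dioxolane | I/C=C(/C)CCC1OCCO1 | intermediate
11 | dimethyl 2-[(2S)-6-[(tert-butyldiphenylsilyl)oxy]-1,5-dioxohexan-2-yl]-2-(2-oxoethyl)propanedioate | O=C[C@@H](CCC(=O)CO[Si](c1ccccc1)(c1ccccc1)C(C)(C)C)C(CC=O)(C(=O)OC)C(=O)OC | intermediate (not isolated)
12 | dimethyl 2β,6α-diformyl-5α-hydroxy-5β-[(tert-butyldiphenylsilyl)oxymethyl]cyclohexane-1,1-dicarboxylate | COC(=O)C1(C(=O)OC)[C@@H](C=O)CC[C@@](O)(CO[Si](c2ccccc2)(c2ccccc2)C(C)(C)C)[C@@H]1C=O | intermediate (not isolated)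
13 | methyl 2β,6α-diformyl-5β-[(tert-butyldiphenylsilyl)oxymethyl]cyclohexane-1β-carboxylate, 1α-carboxyl lactonised onto the 5α-oxygen (bridged γ-lactone) | O=C3[C@]1(C(=O)OC)[C@@H](C=O)CC[C@@](O3)(CO[Si](c4ccccc4)(c4ccccc4)C(C)(C)C)[C@@H]1C=O | intermediate
14 | as 13, with 2β-hydroxymethyl in place of 2β-formyl | O=C3[C@]1(C(=O)OC)[C@@H](CO)CC[C@@](O3)(CO[Si](c4ccccc4)(c4ccccc4)C(C)(C)C)[C@@H]1C=O | intermediate (not isolated)
15 | as 13, with 2β-iodomethyl and 6α-formyl | O=C3[C@]1(C(=O)OC)[C@@H](CI)CC[C@@](O3)(CO[Si](c4ccccc4)(c4ccccc4)C(C)(C)C)[C@@H]1C=O | intermediate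
16 | as 13, with 2β-iodomethyl and 6α-vinyl | O=C3[C@]1(C(=O)OC)[C@@H](CI)CC[C@@](O3)(CO[Si](c4ccccc4)(c4ccccc4)C(C)(C)C)[C@@H]1C=C | intermediate
17 | as 16, with 2β-(iodozinciomethyl) | O=C3[C@]1(C(=O)OC)[C@@H](C[Zn]I)CC[C@@](O3)(CO[Si](c4ccccc4)(c4ccccc4)C(C)(C)C)[C@@H]1C=C | intermediate (not isolated)
18 | as 16, with 2β-[(2Z)-5-(1,3-dioxolan-2-yl)-3-methylpent-2-en-1-yl] | O=C3[C@]1(C(=O)OC)[C@@H](C/C=C(/C)CCC5OCCO5)CC[C@@](O3)(CO[Si](c4ccccc4)(c4ccccc4)C(C)(C)C)[C@@H]1C=C | intermediate
19 | as 16, with 2β-[(2Z)-3-methyl-6-oxohex-2-en-1-yl] | O=C3[C@]1(C(=O)OC)[C@@H](C/C=C(/C)CCC=O)CC[C@@](O3)(CO[Si](c4ccccc4)(c4ccccc4)C(C)(C)C)[C@@H]1C=C | intermediate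
20 | as 16, with 2β-[(2Z,6Z)-7-iodo-3-methylocta-2,6-dien-1-yl] | O=C3[C@]1(C(=O)OC)[C@@H](C/C=C(/C)CC/C=C(/C)I)CC[C@@](O3)(CO[Si](c4ccccc4)(c4ccccc4)C(C)(C)C)[C@@H]1C=C | intermediate
21 | as 20, with 6α-[2-(9-borabicyclo[3.3.1]nonan-9-yl)ethyl] in place of 6α-vinyl | O=C3[C@]1(C(=O)OC)[C@@H](C/C=C(/C)CC/C=C(/C)I)CC[C@@](O3)(CO[Si](c4ccccc4)(c4ccccc4)C(C)(C)C)[C@@H]1CCB5C6CCCC5CCC6 | intermediate (not isolated)
22 | macrocyclic lactone ester: core as 13, with C2β and C6α joined by a (2Z,6Z)-3,7-dimethylnona-2,6-diene-1,9-diyl bridge (C1' on C2) | O=C3[C@]1(C(=O)OC)[C@H]2C/C=C(/C)CC/C=C(/C)CC[C@H]1[C@@](O3)(CC2)CO[Si](c1ccccc1)(c1ccccc1)C(C)(C)C | intermediate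
23 | as 22, with the lactone carbonyl reduced to the lactol (anomeric mixture) | OC3[C@]1(C(=O)OC)[C@H]2C/C=C(/C)CC/C=C(/C)CC[C@H]1[C@@](O3)(CC2)CO[Si](c1ccccc1)(c1ccccc1)C(C)(C)C | intermediate
24 | bridged bicycle with 1β-CO2Me, 1α-vinyl, 5α-OH and 5β-CH2OSi(t-Bu)Ph2 | C=C[C@]1(C(=O)OC)[C@H]2C/C=C(/C)CC/C=C(/C)CC[C@H]1[C@@](O)(CC2)CO[Si](c1ccccc1)(c1ccccc1)C(C)(C)C | intermediate
25 | as 24, with 1α-[2-(9-borabicyclo[3.3.1]nonan-9-yl)ethyl] | B3(C4CCCC3CCC4)CC[C@]1(C(=O)OC)[C@H]2C/C=C(/C)CC/C=C(/C)CC[C@H]1[C@@](O)(CC2)CO[Si](c1ccccc1)(c1ccccc1)C(C)(C)C | intermediate (not isolated)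
26 | as 24, with 1α-(4-methylpent-3-en-1-yl) | CC(C)=CCC[C@]1(C(=O)OC)[C@H]2C/C=C(/C)CC/C=C(/C)CC[C@H]1[C@@](O)(CC2)CO[Si](c1ccccc1)(c1ccccc1)C(C)(C)C | intermediate
27 | as 26, with 1β-CH2OH in place of 1β-CO2Me | CC(C)=CCC[C@]1(CO)[C@H]2C/C=C(/C)CC/C=C(/C)CC[C@H]1[C@@](O)(CC2)CO[Si](c1ccccc1)(c1ccccc1)C(C)(C)C | intermediate
28 | triol: 1β-CH2OH, 5α-OH, 5β-CH2OH | CC(C)=CCC[C@]1(CO)[C@H]2C/C=C(/C)CC/C=C(/C)CC[C@H]1[C@@](O)(CC2)CO | intermediate
29 | as 28, with 5β-CH2OTs | CC(C)=CCC[C@]1(CO)[C@H]2C/C=C(/C)CC/C=C(/C)CC[C@H]1[C@@](O)(CC2)COS(=O)(=O)c1ccc(C)cc1 | intermediate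
30 | as 29, with 1β-CHO | CC(C)=CCC[C@]1(C=O)[C@H]2C/C=C(/C)CC/C=C(/C)CC[C@H]1[C@@](O)(CC2)COS(=O)(=O)c1ccc(C)cc1 | intermediate
31 | (1R,3Z,7Z,11R,12S,15S)-4,8-dimethyl-15-(4-methylpent-3-en-1-yl)spiro[bicyclo[9.3.1]pentadeca-3,7-diene-12,2'-oxirane]-15-carbaldehyde (descriptors assigned by hand; the SMILES is authoritative) | CC(C)=CCC[C@]1(C=O)[C@H]2C/C=C(/C)CC/C=C(/C)CC[C@H]1[C@@]1(CC2)CO1 | target

**Totals**
Total step count: 19. Longest linear sequence: 17 steps (steps 2 and 3, then steps 5–19).

**Steps most likely to fail**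

*Step 5.* What may go wrong: a second Michael addition on the remaining arm outruns ring closure, or catalyst control is lost in the aldol closure (closure through the other chair, giving the C5 epimer). The fallback sets out from 2 and separates the two bond formations with the arms differentiated. Mono-acetalisation of 2 (MeOH, catalytic pyridinium tosylate, partial conversion with recycling) gives dimethyl 2-(2,2-dimethoxyethyl)-2-(2-oxoethyl)propanedioate F1. F1 has only one enolisable formyl group, so the amine-catalysed Michael addition to 5 can be run to completion and should give dimethyl 2-[(2S)-6-[(tert-butyldiphenylsilyl)oxy]-1,5-dioxohexan-2-yl]-2-(2,2-dimethoxyethyl)propanedioate F2. Mild aqueous acid liberates the second formyl group to give 11, now as an isolated compound. 11 is cyclised with the same amine in a separate, dilute enolexo aldolisation and lactonised with acid. The fallback comes back to the route at 13.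

*Step 11.* What may go wrong: oligomerisation and protodeboronation compete with a slow transmetalation and ring closure of the hindered B-alkyl borane across the trans-disposed arms. The fallback sets out from 20 and closes the ring with a preformed alkylzinc under neutral, anhydrous conditions. Hydroboration of 20 with 9-BBN and oxidative work-up (NaBO3) gives the 6α-(2-hydroxyethyl) alkenyl iodide F7. Appel iodination gives the 6α-(2-iodoethyl) compound F8. Zinc inserts only into the alkyl C–I bond to give the alkylzinc iodide F9, which is added slowly to Pd(PPh3)4 under high dilution (intramolecular Negishi coupling). The fallback comes back to the route at 22.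

*Step 6.* What may go wrong: hydride attacks both formyl groups at similar rates, so site selectivity is lost. The fallback sets out from 13 and moves the discriminating event to a reversible acetalisation, so that the reduction is later run on a compound with a single formyl group. 1,2-Bis(trimethylsilyloxy)ethane with catalytic Me3SiOTf at −78 °C should acetalise only the less hindered formyl group and give the 2β-(1,3-dioxolan-2-yl) 6α-formyl lactone ester F3. Tebbe methylenation gives the 2β-(1,3-dioxolan-2-yl) 6α-vinyl lactone ester F4. Dilute acid gives the 2β-formyl 6α-vinyl lactone ester F5. NaBH4 gives the 2β-hydroxymethyl 6α-vinyl lactone ester F6, which is iodinated at once (PPh3, I2, imidazole). The fallback comes back to the route at 16.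

**Further compounds**
F1 | step 5 | dimethyl 2-(2,2-dimethoxyethyl)-2-(2-oxoethyl)propanedioate | COC(CC(CC=O)(C(=O)OC)C(=O)OC)OC
F2 | step 5 | dimethyl 2-[(2S)-6-[(tert-butyldiphenylsilyl)oxy]-1,5-dioxohexan-2-yl]-2-(2,2-dimethoxyethyl)propanedioate | O=C[C@@H](CCC(=O)CO[Si](c1ccccc1)(c1ccccc1)C(C)(C)C)C(CC(OC)OC)(C(=O)OC)C(=O)OC
F3 | step 6 | 2β-(1,3-dioxolan-2-yl) 6α-formyl lactone ester (core as 13) | O=C3[C@]1(C(=O)OC)[C@@H](C5OCCO5)CC[C@@](O3)(CO[Si](c4ccccc4)(c4ccccc4)C(C)(C)C)[C@@H]1C=O
F4 | step 6 | 2β-(1,3-dioxolan-2-yl) 6α-vinyl lactone ester | O=C3[C@]1(C(=O)OC)[C@@H](C5OCCO5)CC[C@@](O3)(CO[Si](c4ccccc4)(c4ccccc4)C(C)(C)C)[C@@H]1C=C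
F5 | step 6 | 2β-formyl 6α-vinyl lactone ester | O=C3[C@]1(C(=O)OC)[C@@H](C=O)CC[C@@](O3)(CO[Si](c4ccccc4)(c4ccccc4)C(C)(C)C)[C@@H]1C=C
F6 | step 6 | 2β-hydroxymethyl 6α-vinyl lactone ester | O=C3[C@]1(C(=O)OC)[C@@H](CO)CC[C@@](O3)(CO[Si](c4ccccc4)(c4ccccc4)C(C)(C)C)[C@@H]1C=C
F7 | step 11 | as 20, with 6α-(2-hydroxyethyl) in place of 6α-vinyl | O=C3[C@]1(C(=O)OC)[C@@H](C/C=C(/C)CC/C=C(/C)I)CC[C@@](O3)(CO[Si](c4ccccc4)(c4ccccc4)C(C)(C)C)[C@@H]1CCO
F8 | step 11 | as 20, with 6α-(2-iodoethyl) | O=C3[C@]1(C(=O)OC)[C@@H](C/C=C(/C)CC/C=C(/C)I)CC[C@@](O3)(CO[Si](c4ccccc4)(c4ccccc4)C(C)(C)C)[C@@H]1CCI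
F9 | step 11 | as 20, with 6α-[2-(iodozincio)ethyl] | O=C3[C@]1(C(=O)OC)[C@@H](C/C=C(/C)CC/C=C(/C)I)CC[C@@](O3)(CO[Si](c4ccccc4)(c4ccccc4)C(C)(C)C)[C@@H]1CC[Zn]I
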